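In a one-step world target climbs to a level and stays there, but the winter run reads 14.8% of the substrate charged at 5.00 min and 4.6% at its last reading. So take that flask in slow motion.

the same everywhere: coupling partner 0.495 M
- midnight: substrate 0.33 M; catalyst 2.4 mM; temperature 20 °C; run made earlier
- winter: substrate 0.33 M; catalyst 4.1 mM; temperature 35 °C; run made earlier
- noon: substrate 0.33 M; catalyst 6 mM; temperature 20 °C; run made earlier
- dawn: substrate 0.21 M; catalyst 8.2 mM; temperature 35 °C; run made earlier
- Monday's: substrate 0.080 M; catalyst 2.5 mM; temperature 35 °C; time 12 min
- Wednesday's: substrate 0.33 M; catalyst 8.2 mM; temperature 35 °C; time 25 min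

| midnight: time / min | midnight: target / % | winter: time / min | winter: target / % | noon: time / min | noon: target / % | dawn: time / min | dawn: target / % |
|---|---|---|---|---|---|---|---|
| 4.00 | 8.3 | 2.00 | 12.2 | 12.0 | 9.8 | 2.00 | 13.2 |
| 10.0 | 10.1 | 5.00 | 14.8 | 25.0 | 8.0 | 5.00 | 15.6 |
| 20.0 | 9.1 | 10.0 | 12.8 | 40.0 | 6.3 | 10.0 | 11.9 |
| 50.0 | 5.6 | 25.0 | 4.6 | 50.0 | 5.8 | 25.0 | 4.3 |

(scatter of a reading: 0.5 percentage points)

- what may be going on: substrate + coupling partner <-> isomer of the product; substrate + coupling partner <-> target; target + catalyst <-> isomer of the product + catalyst; coupling partner -> decomposed reagent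

* which of the two ends with the higher amount of target, in percent of the substrate charged ("neither" if they lie within 2 percentage points) (Monday's / Wednesday's / neither)
* target at the end, in percent of the substrate charged, Monday's
* target at the end, in percent of the substrate charged, Wednesday's

In the first instants target climbs quickly: by 2.00 min the winter run already reads 12.2%. In the middle, at 5.00 min, the winter run reads 14.8%, and the dawn run, with twice the catalyst and less substrate, reads 15.6%.

Then comes the fall. Between 10.0 min and 25.0 min the winter readings give 10.2 min, and that is the fall half-time, the time in which target halves past its peak. The dawn readings give 10.2 min. The two readings of the half-time agree although catalyst and substrate both differ between these runs, so I read the fall as coupling partner decaying, with target following it back in a quasi-equilibrium.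

My reckoning follows from that. Wednesday's flask is read at 25 min, where the winter and dawn runs read 4.6% and 4.3%, so I expect about 4.45%. Monday's flask is read at 12 min, and the winter reading at 10.0 min, carried forward on the fall half-time, gives 11.2%.

The forecast named Monday's, with 11.2% for Monday's flask and 4.4% for Wednesday's, on the ground that “Percent yield then depends mostly on time and temperature”.

The flask gives Monday's: 13.0% for Monday's flask and 3.74% for Wednesday's.

    substrate + coupling partner ⇌ isomer of the product (K = 20.0 M⁻¹, k = 0.0490 M⁻¹ min⁻¹, Ea = 77.0 kJ mol⁻¹, ΔH = −34.0 kJ mol⁻¹)
    substrate + coupling partner ⇌ target (K = 0.810 M⁻¹, k = 0.210 M⁻¹ min⁻¹, Ea = 54.0 kJ mol⁻¹, ΔH = 48.0 kJ mol⁻¹)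
    target + catalyst ⇌ isomer of the product + catalyst, rate k3*[catalyst]*[target] forward; the back reaction follows from the equilibrium constant (k = 4.40 M⁻¹ min⁻¹, Ea = 45.0 kJ mol⁻¹)
    coupling partner → decomposed reagent (k = 0.0810 min⁻¹, Ea = 88.0 kJ mol⁻¹)
    (constants at 35 °C)

The difference in time is the main reason for the gap: Monday's flask, read at Wednesday's 25 min, stands at 5.05%, and your fall half-time, carrying its 13.0% over the extra 13.0 min, gives 5.37%. Run the same half-time backwards on Wednesday's flask: from 3.74% at 25 min it gives 7.38% at 15 min, where that flask holds 8.08%.

The earlier runs and the new flask stem from a simulated flask with made-up constants.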